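**Retrosynthetic overview**
1. Target 17 ← its 10‑O‑TBS ether 16 ← alcohol 14. The C8 (R)‑2‑methylbutanoate goes on last, the C9 angelate before ring closure, and C10–OH is carried as a silyl ether.
2. The four‑membered ring is formed last: the C2–C7 bond comes from an epoxide‑derived tertiary C7 cation captured by the C2=C3 π‑bond of a silyl dienol ether (the himachalyl → longipinyl closure), which also delivers C8–OH.
3. The C7–C8 epoxide comes from allylic alcohol 8 by hydroxyl‑directed epoxidation; 8 comes from trienone 6 by γ,δ‑epoxidation and SmI2 opening, which sets C9–O trans to C10–O.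
4. The seven‑membered ring comes from a (4+3) annulation of 2‑methylfuran with the tertiary cation/enol ether pair released from the cyclopropane of carenone 2, followed by β‑elimination of the ether bridge.
5. Ring order: six‑membered (from (+)‑3‑carene, which fixes C1) → seven‑membered → four‑membered.

Assumptions: the ester at C8 is (R)‑2‑methylbutanoate, as the given SMILES specifies. Locants are biogenetic (farnesane): C1/C6 ring fusion, C2–C5 the rest of the six‑membered ring (3‑Me, 5‑C=O), C7 (Me), C8, C9, C10, C11 (Me2) the rest of the seven‑membered ring; "lower face" is the face of the seven‑membered ring that carries C2 and C5.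

**Step 1**
Reactants: 1 (+)-3-carene
Product: 2 (1R,6S)-4,7,7-trimethylbicyclo[4.1.0]hept-3-en-2-one (car-3-en-5-one)
Conditions: t-BuOOH, CrO3 (5 mol %), CH2Cl2, rt
Reagents that add atoms: tert-butyl hydroperoxide, CC(C)(C)OO
Why: Chromium‑catalysed allylic oxidation at the ring CH2 flanked by the alkene and the cyclopropane, a known route to this enone; no stereocentre is touched.

**Step 2**
Reactants: 2 car-3-en-5-one; 3 2-methylfuran
Product: 4 7,10-epoxyhimachala-3,8-dien-5-one (H-1/H-6 cis; ether bridge on the lower face)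
Conditions: TMSOTf (20 mol %), CH2Cl2, −78 °C
Reagents that add atoms: none
Why: Proposed new method: the silyl‑activated cyclopropyl ketone opens at C6–C11 to a tertiary cation/silyl dienol ether pair, 2‑methylfuran adds through its free α‑carbon, and the C6 enol ether closes on the methyl‑bearing furanium carbon (stepwise (4+3) annulation; closest known reactions are Lewis‑acid (4+3) annulations of donor–acceptor cyclopropanes with dienes and silyl triflate‑mediated furan (4+3) cycloadditions of silyloxyallyl cations); C1 is untouched, and axial attack of the enol ether in a chair‑like closure should give the cis fusion and place the ether bridge on the C2/C5 face, which fixes C10.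

**Step 3**
Reactants: 4 7,10-epoxyhimachala-3,8-dien-5-one
Product: 6 10-(tert-butyldimethylsilyloxy)himachala-3,6,8-trien-5-one, via lithium alkoxide 5 (not isolated)
Conditions: LiN(iPr)2, THF, −78 to −30 °C; then TBSOTf, −78 °C
Reagents that add atoms: tert-butyldimethylsilyl trifluoromethanesulfonate, CC(C)(C)[Si](C)(C)OS(=O)(=O)C(F)(F)F
Why: Kinetic α′‑deprotonation at C6 triggers E1cB β‑elimination of the C7 ether oxygen (the known ring opening of oxabicyclic β‑alkoxy ketones) and the C10 alkoxide is silylated in the same flask; C1 and C10 are unchanged.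

**Step 4**
Reactants: 6 10-(tert-butyldimethylsilyloxy)himachala-3,6,8-trien-5-one
Product: 7 8,9-epoxy-10-(tert-butyldimethylsilyloxy)himachala-3,6-dien-5-one (epoxide on the upper face)
Conditions: mCPBA, CH2Cl2, 0 °C
Reagents that add atoms: 3-chloroperoxybenzoic acid, OOC(=O)c1cccc(Cl)c1
Why: Prilezhaev epoxidation takes the γ,δ‑double bond, the only one not directly attached to the carbonyl, on the face opposite the allylic silyl ether, which sets C8–O and C9–O trans to C10–O.

**Step 5**
Reactants: 7 8,9-epoxy-10-(tert-butyldimethylsilyloxy)himachala-3,6-dien-5-one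
Product: 8 9-hydroxy-10-(tert-butyldimethylsilyloxy)himachala-3,7-dien-5-one (9-OH upper face; H-1/H-6 cis)
Conditions: SmI2, THF/MeOH, −78 °C
Reagents that add atoms: none
Why: SmI2 reductive opening of a γ,δ‑epoxy enone (known for vinylogous epoxy carbonyls) cleaves C8–O and keeps C9–O, and kinetic α‑protonation of the samarium dienolate from the less hindered upper face should give the β,γ‑enone with H‑6 cis to H‑1.

**Step 6**
Reactants: 8 9-hydroxy-10-(tert-butyldimethylsilyloxy)himachala-3,7-dien-5-one
Product: 9 7,8-epoxy-9-hydroxy-10-(tert-butyldimethylsilyloxy)himachal-3-en-5-one (epoxide cis to 9-OH)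
Conditions: VO(acac)2 (5 mol %), t-BuOOH, CH2Cl2, 0 °C to rt
Reagents that add atoms: tert-butyl hydroperoxide, CC(C)(C)OO
Why: Vanadium‑catalysed hydroxyl‑directed epoxidation of the allylic alcohol delivers oxygen to C7=C8 syn to the C9 hydroxyl and leaves the enone alone.

**Step 7**
Reactants: 9 7,8-epoxy-9-hydroxy-10-(tert-butyldimethylsilyloxy)himachal-3-en-5-one; 10 angelic acid
Product: 11 9-angeloyloxy-7,8-epoxy-10-(tert-butyldimethylsilyloxy)himachal-3-en-5-one
Conditions: 2,4,6-trichlorobenzoyl chloride, Et3N, toluene, rt; then DMAP (cat.), rt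
Reagents that add atoms: none
Why: Yamaguchi esterification of the only free hydroxyl; the mixed‑anhydride protocol at room temperature preserves the Z (angelate) geometry.

**Step 8**
Reactants: 11 9-angeloyloxy-7,8-epoxy-10-(tert-butyldimethylsilyloxy)himachal-3-en-5-one
Product: 12 9-angeloyloxy-7,8-epoxy-10-(tert-butyldimethylsilyloxy)-5-(trimethylsilyloxy)himachala-2,4-diene
Conditions: TMSOTf, Et3N, CH2Cl2, −78 °C
Reagents that add atoms: trimethylsilyl trifluoromethanesulfonate, C[Si](C)(C)OS(=O)(=O)C(F)(F)F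
Why: Soft enolisation removes the unhindered γ‑hydrogen at C2 to give the linear endocyclic silyl dienol ether, while the hindered C6–H and the epoxide are expected to survive at −78 °C; no stereocentre changes.

**Step 9**
Reactants: 12 9-angeloyloxy-7,8-epoxy-10-(tert-butyldimethylsilyloxy)-5-(trimethylsilyloxy)himachala-2,4-diene
Product: 14 9-angeloyloxy-8-hydroxy-10-(tert-butyldimethylsilyloxy)longipin-3-en-5-one, via trimethylsilyl ether 13 (not isolated)
Conditions: TMSOTf (10 mol %), CH2Cl2, −78 to −40 °C; then aq. citric acid, MeOH, 0 °C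
Reagents that add atoms: none
Why: Proposed new method: the silylated epoxide ionises at tertiary C7 and the γ‑carbon (C2) of the silyl dienol ether attacks it from the face opposite the oxygen (intramolecular vinylogous Mukaiyama‑type epoxide opening, the flask version of the himachalyl‑to‑longipinyl closure; closest known reactions are Lewis‑acid epoxide‑initiated cyclisations terminated by silyl enol ethers and γ‑alkylation of silyl dienol ethers by tertiary cations), with epoxide strain offsetting cyclobutane strain; inversion at C7 sets C7 and C2, C8–O keeps its face, and silyl loss gives the enone irreversibly.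

**Step 10**
Reactants: 14 9-angeloyloxy-8-hydroxy-10-(tert-butyldimethylsilyloxy)longipin-3-en-5-one; 15 (R)-2-methylbutanoic acid
Product: 16 9-angeloyloxy-8-[(R)-2-methylbutanoyloxy]-10-(tert-butyldimethylsilyloxy)longipin-3-en-5-one
Conditions: 2,4,6-trichlorobenzoyl chloride, Et3N, toluene, rt; then DMAP (cat.), rt
Reagents that add atoms: none
Why: Yamaguchi esterification of the single free (neopentyl) hydroxyl; the acid's stereocentre is carried in unchanged.

**Step 11**
Reactants: 16 9-angeloyloxy-8-[(R)-2-methylbutanoyloxy]-10-(tert-butyldimethylsilyloxy)longipin-3-en-5-one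
Product: 17 CNP0202800.1
Conditions: HF·pyridine, THF, 0 °C to rt
Reagents that add atoms: none
Why: Fluoride cleavage of the silyl ether under acidic, non‑basic conditions that avoid acyl migration and angelate isomerisation.

**Compound list**
1 | (+)-3-carene, (1S,6R)-3,7,7-trimethylbicyclo[4.1.0]hept-3-ene | CC1=CC[C@@H]2[C@H](C1)C2(C)C | starting material
2 | (1R,6S)-4,7,7-trimethylbicyclo[4.1.0]hept-3-en-2-one (car-3-en-5-one) | CC1=CC(=O)[C@@H]2[C@H](C1)C2(C)C | intermediate
3 | 2-methylfuran | Cc1ccco1 | starting material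
4 | 7,10-epoxyhimachala-3,8-dien-5-one; H-1/H-6 cis, ether bridge on the lower face | CC1=CC(=O)[C@@H]2[C@H](C1)C(C)(C)[C@H]1C=C[C@]2(C)O1 | intermediate
5 | lithium 5-oxohimachala-3,6,8-trien-10-olate | CC1=CC(=O)C2=C(C)C=C[C@@H]([O-])C(C)(C)[C@H]2C1.[Li+] | intermediate
6 | 10-(tert-butyldimethylsilyloxy)himachala-3,6,8-trien-5-one; 10-O on the lower face | CC1=CC(=O)C2=C(C)C=C[C@@H](O[Si](C)(C)C(C)(C)C)C(C)(C)[C@H]2C1 | intermediate
7 | 8,9-epoxy-10-(tert-butyldimethylsilyloxy)himachala-3,6-dien-5-one; epoxide on the upper face, trans to 10-O | CC1=CC(=O)C2=C(C)[C@@H]3O[C@@H]3[C@@H](O[Si](C)(C)C(C)(C)C)C(C)(C)[C@H]2C1 | intermediate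
8 | 9-hydroxy-10-(tert-butyldimethylsilyloxy)himachala-3,7-dien-5-one; 9-OH upper face, H-1/H-6 cis | CC1=CC(=O)[C@H]2C(C)=C[C@H](O)[C@@H](O[Si](C)(C)C(C)(C)C)C(C)(C)[C@H]2C1 | intermediate
9 | 7,8-epoxy-9-hydroxy-10-(tert-butyldimethylsilyloxy)himachal-3-en-5-one; epoxide upper face, cis to 9-OH | CC1=CC(=O)[C@H]2[C@]3(C)O[C@@H]3[C@H](O)[C@@H](O[Si](C)(C)C(C)(C)C)C(C)(C)[C@H]2C1 | intermediate
10 | angelic acid, (Z)-2-methylbut-2-enoic acid | C/C=C(/C)C(=O)O | starting material
11 | 9-angeloyloxy-7,8-epoxy-10-(tert-butyldimethylsilyloxy)himachal-3-en-5-one | CC1=CC(=O)[C@H]2[C@]3(C)O[C@@H]3[C@H](OC(=O)/C(C)=C\C)[C@@H](O[Si](C)(C)C(C)(C)C)C(C)(C)[C@H]2C1 | intermediate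
12 | 9-angeloyloxy-7,8-epoxy-10-(tert-butyldimethylsilyloxy)-5-(trimethylsilyloxy)himachala-2,4-diene | C[Si](C)(C)OC1=CC(C)=C[C@H]2[C@@H]1[C@]3(C)O[C@@H]3[C@H](OC(=O)/C(C)=C\C)[C@@H](O[Si](C)(C)C(C)(C)C)C2(C)C | intermediate
13 | 9-angeloyloxy-10-(tert-butyldimethylsilyloxy)-8-(trimethylsilyloxy)longipin-3-en-5-one | C/C=C(/C)C(=O)O[C@@H]1[C@@H](O[Si](C)(C)C(C)(C)C)C(C)(C)[C@@H]2[C@H]3C(=O)C=C(C)[C@@H]2[C@@]3(C)[C@@H]1O[Si](C)(C)C | intermediate
14 | 9-angeloyloxy-8-hydroxy-10-(tert-butyldimethylsilyloxy)longipin-3-en-5-one; 8-OH and 9-O upper face, 10-O lower face | C/C=C(/C)C(=O)O[C@@H]1[C@@H](O[Si](C)(C)C(C)(C)C)C(C)(C)[C@@H]2[C@H]3C(=O)C=C(C)[C@@H]2[C@@]3(C)[C@@H]1O | intermediate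
15 | (R)-2-methylbutanoic acid | CC[C@@H](C)C(=O)O | starting material
16 | 9-angeloyloxy-8-[(R)-2-methylbutanoyloxy]-10-(tert-butyldimethylsilyloxy)longipin-3-en-5-one | C/C=C(/C)C(=O)O[C@@H]1[C@@H](O[Si](C)(C)C(C)(C)C)C(C)(C)[C@@H]2[C@H]3C(=O)C=C(C)[C@@H]2[C@@]3(C)[C@@H]1OC(=O)[C@H](C)CC | intermediate
17 | CNP0202800.1, 9-angeloyloxy-10-hydroxy-8-[(R)-2-methylbutanoyloxy]longipin-3-en-5-one | C/C=C(/C)C(=O)O[C@@H]1[C@@H](O)C(C)(C)[C@@H]2[C@H]3C(=O)C=C(C)[C@@H]2[C@@]3(C)[C@@H]1OC(=O)[C@H](C)CC | target

**Totals**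
Total step count: 11. Longest linear sequence: 11 steps (1 → 17).

**Steps most likely to fail, with fallbacks**

Step 2 (the (4+3) annulation may stop at Friedel–Crafts alkylation of the furan, or give the other bridge orientation). The fallback sets out from 2 and separates cation generation from enol ether formation. HCl (Et2O, 0 °C) opens the cyclopropane to (S)-5-(2-chloropropan-2-yl)-3-methylcyclohex-2-en-1-one F1. LiN(iPr)2/Me3SiCl then gives its cross‑conjugated trimethylsilyl dienol ether F2. AgOTf with 2‑methylfuran at −78 °C abstracts chloride, so furan capture and closure by the pre‑formed C6 enol ether follow without a free Brønsted acid. The route is rejoined at 4.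

Step 8 (amine/silyl triflate may open the β,γ‑epoxy ketone, or enolise towards C6 or the C3 methyl). The fallback sets out from 11 and uses no silyl ether. 11 is complexed with aluminum tris(2,6-diphenylphenoxide) and deprotonated at C2 with lithium 2,2,6,6-tetramethylpiperidide (toluene/THF, −78 °C). The bulky aluminium shields C6, and the γ‑carbanion opens the aluminium‑bound epoxide at C7 in the same flask. The route is rejoined at 14, with 12 and 13 bypassed; this fallback makes no compound outside the list (F0).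

Step 9 (the four‑membered ring closure may lose to epoxide rearrangement or elimination). The fallback sets out from 8 and forms the C2–C7 bond through a metal allyl instead. Methyl chloroformate/pyridine gives the 9-O-methoxycarbonyl derivative of 8 F3. An iridium‑catalysed intramolecular allylic alkylation ([Ir(cod)Cl]2, P(OPh)3, LiN(SiMe3)2, aluminum tris(2,6-diphenylphenoxide)) joins C2 to the methyl‑bearing allyl terminus C7 with loss of CO2, giving 10-(tert-butyldimethylsilyloxy)longipina-3,8-dien-5-one F4. OsO4/NMO adds anti to the allylic silyl ether on the exposed face to give 8,9-dihydroxy-10-(tert-butyldimethylsilyloxy)longipin-3-en-5-one F5. Yamaguchi angeloylation of the less hindered C9 hydroxyl rejoins the route at 14.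

**Further compounds**
F1 | step 2 | (S)-5-(2-chloropropan-2-yl)-3-methylcyclohex-2-en-1-one | CC1=CC(=O)C[C@H](C1)C(C)(C)Cl
F2 | step 2 | (S)-5-(2-chloropropan-2-yl)-3-methyl-1-(trimethylsilyloxy)cyclohexa-1,3-diene (cross-conjugated silyl dienol ether of F1) | CC1=CC(O[Si](C)(C)C)=C[C@H](C1)C(C)(C)Cl
F0 | step 8 | none | none
F3 | step 9 | 9-(methoxycarbonyloxy)-10-(tert-butyldimethylsilyloxy)himachala-3,7-dien-5-one | CC1=CC(=O)[C@H]2C(C)=C[C@H](OC(=O)OC)[C@@H](O[Si](C)(C)C(C)(C)C)C(C)(C)[C@H]2C1
F4 | step 9 | 10-(tert-butyldimethylsilyloxy)longipina-3,8-dien-5-one | C1[C@@H](O[Si](C)(C)C(C)(C)C)C(C)(C)[C@@H]2[C@H]3C(=O)C=C(C)[C@@H]2[C@@]3(C)C=1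
F5 | step 9 | 8,9-dihydroxy-10-(tert-butyldimethylsilyloxy)longipin-3-en-5-one | O[C@@H]1[C@@H](O[Si](C)(C)C(C)(C)C)C(C)(C)[C@@H]2[C@H]3C(=O)C=C(C)[C@@H]2[C@@]3(C)[C@@H]1O
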